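**Plan** (guaiane numbering: C1–C15, O8 is the oxygen on C8, C11 is the CMe2–O carbon)
- Cuts, in retrosynthetic order: the two ester C–O bonds; C4=C5 (aldol condensation of a 2-(2-oxobutyl)cycloheptanone); C6–C7 (radical ring closure); C5–C6 (methylenation of a lactone carbonyl); C1–C2 and C10–C14 together (one-pot cuprate addition and enolate alkylation); C1=C10 (ring-closing metathesis), O8–C5 (acylation), C8–C9 (allylation of 3-methylbut-2-enal).
- Enabling feature: O8 and C5 lie 1,4 across the seven-membered ring, so the C5 ketone of the cycloheptanone stage can be held as a ketal with O8. Ring C5–C6–C7–C8–C9–C10–C1 is then an 8-oxabicyclo[3.2.1]octane whose two-carbon bridge is C6–C7, made by 5-exo closure of a CH2 radical on ketal carbon C5 onto the C7=C11 alkene on C8 of an oxane (ring O8–C5–C1–C10–C9–C8).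
- Forward order: oxane (δ-lactone) ring first; then the seven-membered carbocycle by C6–C7, in bridged form and with C11–OH installed in the same step; then the cyclopentenone ring (C1–C5) by unmasking and aldol condensation; esters last.
- Stereochemistry: C8 from a Brown allylation; C10 by cuprate addition trans to the C8 substituent; C1 by alkylation trans to the C10 methyl; C7 from the O8–C5 tether (exo attack). All centres are relayed from C8.

Key step: step 8

Remark: compound 2 is used as its commercial solution; the lactone-derived enol ether 13 is carried on crude.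

**Step 1**
Reactants: 1 3-methylbut-2-enal; 2 (+)-B-allyldiisopinocampheylborane
Product: 4 (4R)-6-methylhepta-1,5-dien-4-ol, via borinate ester 3 (not isolated)
Conditions: Et2O, −78 °C; then NaOH, H2O2, rt
Reagents that add atoms: none
Why: Brown allylation through a chair (Zimmerman–Traxler) transition state, in which the (+)-Ipc2B reagent (from (−)-α-pinene) should deliver allyl 1,2 to the Re face of the enal carbonyl and so set C8 as R.

**Step 2**
Reactants: 4 (4R)-6-methylhepta-1,5-dien-4-ol; 5 acryloyl chloride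
Product: 6 (4R)-6-methylhepta-1,5-dien-4-yl prop-2-enoate
Conditions: Et3N, DMAP (cat.), CH2Cl2, 0 °C
Reagents that add atoms: none
Why: Standard O-acylation of a secondary allylic alcohol with an acid chloride under amine base and DMAP catalysis, which does not touch the stereocenter.

**Step 3**
Reactants: 6 (4R)-6-methylhepta-1,5-dien-4-yl prop-2-enoate
Product: 7 (6R)-6-(2-methylprop-1-en-1-yl)-5,6-dihydro-2H-pyran-2-one
Conditions: second-generation Grubbs catalyst RuCl2(=CHPh)(PCy3)(H2IMes) (cat.), CH2Cl2 (dilute), 40 °C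
Reagents that add atoms: none
Why: Ring-closing olefin metathesis between the terminal allyl alkene and the acrylate closes the six-membered unsaturated lactone with loss of ethene, the trisubstituted 2-methylprop-1-enyl alkene being too hindered to compete.

**Step 4**
Reactants: 7 (6R)-6-(2-methylprop-1-en-1-yl)-5,6-dihydro-2H-pyran-2-one; 8 1-bromobut-2-yne
Product: 10 (3R,4S,6R)-3-(but-2-yn-1-yl)-4-methyl-6-(2-methylprop-1-en-1-yl)oxan-2-one, via lithium enolate 9 (not isolated)
Conditions: Me2CuLi (from MeLi and CuI, slight excess), Et2O, −78 to −40 °C; then 8, DMPU, THF, −78 to −20 °C; aq. NH4Cl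
Reagents that add atoms: lithium dimethylcuprate, [Li+].C[Cu-]C
Why: Tandem conjugate addition–enolate alkylation (vicinal difunctionalization), in which the Gilman cuprate should attack the half-chair of the unsaturated δ-lactone axially, with the C8 alkenyl group pseudo-equatorial, so that the new C10 methyl is trans to that group (C10 = S), and lithium enolate 9 is then alkylated in the same flask by the reactive propargylic bromide on the face anti to the adjacent C10 methyl to give the 3,4-trans lactone (C1 = R), the cuprate being kept to a slight excess so that no dialkylcuprate is left to attack the bromide.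

**Step 5**
Reactants: 10 (3R,4S,6R)-3-(but-2-yn-1-yl)-4-methyl-6-(2-methylprop-1-en-1-yl)oxan-2-one
Product: 11 (3R,4S,6R)-4-methyl-6-(2-methylprop-1-en-1-yl)-3-(2-oxobutyl)oxan-2-one
Conditions: NaAuCl4 (cat.), EtOH–H2O, rt
Reagents that add atoms: water, O
Why: Gold-catalysed alkyne hydration with anchimeric assistance, in which 5-exo-dig attack of the lactone carbonyl oxygen on the activated alkyne should place the new ketone on C3 (γ-keto lactone) and not on C4.

**Step 6**
Reactants: 11 (3R,4S,6R)-4-methyl-6-(2-methylprop-1-en-1-yl)-3-(2-oxobutyl)oxan-2-one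
Product: 12 (3R,4S,6R)-3-[(2-ethyl-1,3-dioxolan-2-yl)methyl]-4-methyl-6-(2-methylprop-1-en-1-yl)oxan-2-one
Conditions: TMSOCH2CH2OTMS, TMSOTf (cat.), CH2Cl2, −78 to −20 °C; pyridine quench
Reagents that add atoms: 1,2-bis(trimethylsilyloxy)ethane, C[Si](C)(C)OCCO[Si](C)(C)C
Why: Noyori ketalization at low temperature masks the C3 ketone as a dioxolane, so that only the lactone carbonyl is methylenated next and the side chain offers no radical acceptor later.

**Step 7**
Reactants: 12 (3R,4S,6R)-3-[(2-ethyl-1,3-dioxolan-2-yl)methyl]-4-methyl-6-(2-methylprop-1-en-1-yl)oxan-2-one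
Product: 14 (2S,3R,4S,6R)-2-(bromomethyl)-3-[(2-ethyl-1,3-dioxolan-2-yl)methyl]-2-methoxy-4-methyl-6-(2-methylprop-1-en-1-yl)oxane, via enol ether 13 (not isolated)
Conditions: Cp2TiMe2, toluene, 70 °C, dark; filtration through basic alumina; then NBS, MeOH, NaHCO3, CH2Cl2, −78 °C
Reagents that add atoms: dimethyltitanocene, C[Ti](C)(C1C=CC=C1)C1C=CC=C1; N-bromosuccinimide, O=C1CCC(=O)N1Br; methanol, CO
Why: Petasis methylenation of the lactone carbonyl brings in C6 as an exocyclic enol ether, and its bromo-alkoxylation (haloacetal formation of the Ueno–Stork type) should add methanol axially and trans to the C8 alkenyl group, leaving CH2Br cis to that group on the oxane ring (ketal C5 = S).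

**Step 8**
Reactants: 14 (2S,3R,4S,6R)-2-(bromomethyl)-3-[(2-ethyl-1,3-dioxolan-2-yl)methyl]-2-methoxy-4-methyl-6-(2-methylprop-1-en-1-yl)oxane
Product: 16 2-[(1R,2R,3S,5R,6S)-2-[(2-ethyl-1,3-dioxolan-2-yl)methyl]-1-methoxy-3-methyl-8-oxabicyclo[3.2.1]octan-6-yl]propan-2-ol, via hydroperoxide 15 (not isolated)
Conditions: Bu3SnH (syringe pump), dry air (slow stream), toluene (high dilution), 40 °C
Reagents that add atoms: dioxygen, O=O
Why: Bu3Sn• abstracts bromine from 14 to give the primary C6 radical on ketal carbon C5; in the chair conformer that holds CH2• and the C8 alkenyl group 1,3-diaxial across O8 it adds to C7, the unsubstituted alkene terminus, and the tertiary C11 radical is intercepted by O2, hydroperoxide 15 being reduced in the flask by the stannane to alcohol 16. The closest known reaction type is the Ueno–Stork haloacetal radical cyclization run under oxygenative tin hydride conditions (Bu3SnH/O2). The new C6–C7 bond closes the oxolane ring O8–C5–C6–C7–C8 in the 5-exo-trig mode and thereby, as the two-carbon bridge of an 8-oxabicyclo[3.2.1]octane, the seven-membered carbocycle C5–C6–C7–C8–C9–C10–C1. C7 is controlled by the O8–C5 tether, which forces attack on the alkene face syn to O8, and by allylic 1,3-strain of the cis methyl group, which keeps the C=CMe2 unit turned away from C9, so that C11 should end exo and cis to O8 as in the target. The step needs cyclization to outrun capture of the C6 radical by stannane or O2, and attack at C7 and not C11: slow stannane addition and a thin air stream keep both traps scarce, the diaxial partners are already within bonding distance, the C1 side chain carries no acceptor, and only attack at C7 gives a five-membered ring and a tertiary radical.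

**Step 9**
Reactants: 16 2-[(1R,2R,3S,5R,6S)-2-[(2-ethyl-1,3-dioxolan-2-yl)methyl]-1-methoxy-3-methyl-8-oxabicyclo[3.2.1]octan-6-yl]propan-2-ol
Product: 18 (5S,6R,8S,8aR)-6-hydroxy-5-(2-hydroxypropan-2-yl)-3,8-dimethyl-4,5,6,7,8,8a-hexahydroazulen-2(1H)-one, via hydroxy diketone 17 (not isolated)
Conditions: 1 M HCl, THF, rt; then KOH, MeOH, 50 °C
Reagents that add atoms: water, O
Why: Aqueous acid hydrolyses the bridged methyl ketal and the dioxolane to the 1,4-diketone, and hydroxide then drives the intramolecular aldol condensation of the ethyl ketone α-carbon C4 onto the C5 ketone to the fused tetrasubstituted cyclopentenone (favoured over the bridged mode), with C1 expected to stay trans to the C10 methyl because that is also the more stable arrangement.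

**Step 10**
Reactants: 18 (5S,6R,8S,8aR)-6-hydroxy-5-(2-hydroxypropan-2-yl)-3,8-dimethyl-4,5,6,7,8,8a-hexahydroazulen-2(1H)-one
Product: 19 (5S,6R,8S,8aR)-5-(2-hydroxypropan-2-yl)-3,8-dimethyl-2-oxo-1,2,4,5,6,7,8,8a-octahydroazulen-6-yl propanoate
Conditions: (EtCO)2O, pyridine, DMAP (cat.), CH2Cl2, 0 °C
Reagents that add atoms: propanoic anhydride, CCC(=O)OC(=O)CC
Why: Chemoselective DMAP-catalysed acylation, in which the secondary C8 alcohol is esterified while the hindered tertiary C11 alcohol should stay free.

**Step 11**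
Reactants: 19 (5S,6R,8S,8aR)-5-(2-hydroxypropan-2-yl)-3,8-dimethyl-2-oxo-1,2,4,5,6,7,8,8a-octahydroazulen-6-yl propanoate
Product: 20 (5S,6R,8S,8aR)-5-(2-acetoxypropan-2-yl)-3,8-dimethyl-2-oxo-1,2,4,5,6,7,8,8a-octahydroazulen-6-yl propanoate
Conditions: Ac2O, Et3N, DMAP, CH2Cl2, rt to 40 °C
Reagents that add atoms: acetic anhydride, CC(=O)OC(C)=O
Why: Steglich-type DMAP-catalysed acetylation of the remaining tertiary alcohol under mildly basic conditions that should not epimerise C1 completes the target.

**Compound list**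
1 | 3-methylbut-2-enal | CC(C)=CC=O | starting material
2 | (+)-B-allyldiisopinocampheylborane, (+)-Ipc2B(allyl) | C=CCB([C@H]1C[C@H]2C[C@@H]([C@@H]1C)C2(C)C)[C@H]1C[C@H]2C[C@@H]([C@@H]1C)C2(C)C | starting material
3 | (4R)-6-methylhepta-1,5-dien-4-yl diisopinocampheylborinate | C=CC[C@@H](OB([C@H]1C[C@H]2C[C@@H]([C@@H]1C)C2(C)C)[C@H]1C[C@H]2C[C@@H]([C@@H]1C)C2(C)C)C=C(C)C | intermediate (not isolated)
4 | (4R)-6-methylhepta-1,5-dien-4-ol | C=CC[C@@H](O)C=C(C)C | intermediate
5 | acryloyl chloride | C=CC(Cl)=O | starting material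
6 | (4R)-6-methylhepta-1,5-dien-4-yl prop-2-enoate | C=CC[C@@H](OC(=O)C=C)C=C(C)C | intermediate
7 | (6R)-6-(2-methylprop-1-en-1-yl)-5,6-dihydro-2H-pyran-2-one | O=C1C=CC[C@H](C=C(C)C)O1 | intermediate
8 | 1-bromobut-2-yne | CC#CCBr | starting material
9 | lithium (4S,6R)-4-methyl-6-(2-methylprop-1-en-1-yl)-5,6-dihydro-4H-pyran-2-olate (lithium enolate) | [Li+].[O-]C1=C[C@@H](C)C[C@H](C=C(C)C)O1 | intermediate (not isolated)
10 | (3R,4S,6R)-3-(but-2-yn-1-yl)-4-methyl-6-(2-methylprop-1-en-1-yl)oxan-2-one | O=C1[C@H](CC#CC)[C@@H](C)C[C@H](C=C(C)C)O1 | intermediate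
11 | (3R,4S,6R)-4-methyl-6-(2-methylprop-1-en-1-yl)-3-(2-oxobutyl)oxan-2-one | O=C1[C@H](CC(=O)CC)[C@@H](C)C[C@H](C=C(C)C)O1 | intermediate
12 | (3R,4S,6R)-3-[(2-ethyl-1,3-dioxolan-2-yl)methyl]-4-methyl-6-(2-methylprop-1-en-1-yl)oxan-2-one | O=C1[C@H](CC2(CC)OCCO2)[C@@H](C)C[C@H](C=C(C)C)O1 | intermediate
13 | (3R,4S,6R)-3-[(2-ethyl-1,3-dioxolan-2-yl)methyl]-4-methyl-2-methylidene-6-(2-methylprop-1-en-1-yl)oxane | C=C1[C@H](CC2(CC)OCCO2)[C@@H](C)C[C@H](C=C(C)C)O1 | intermediate (not isolated)
14 | (2S,3R,4S,6R)-2-(bromomethyl)-3-[(2-ethyl-1,3-dioxolan-2-yl)methyl]-2-methoxy-4-methyl-6-(2-methylprop-1-en-1-yl)oxane | CO[C@@]1(CBr)[C@H](CC2(CC)OCCO2)[C@@H](C)C[C@H](C=C(C)C)O1 | intermediate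
15 | (1R,2R,3S,5R,6S)-2-[(2-ethyl-1,3-dioxolan-2-yl)methyl]-6-(2-hydroperoxypropan-2-yl)-1-methoxy-3-methyl-8-oxabicyclo[3.2.1]octane | CO[C@]12C[C@H](C(C)(C)OO)[C@H](O1)C[C@H](C)[C@H]2CC1(CC)OCCO1 | intermediate (not isolated)
16 | 2-[(1R,2R,3S,5R,6S)-2-[(2-ethyl-1,3-dioxolan-2-yl)methyl]-1-methoxy-3-methyl-8-oxabicyclo[3.2.1]octan-6-yl]propan-2-ol | CO[C@]12C[C@H](C(C)(C)O)[C@H](O1)C[C@H](C)[C@H]2CC1(CC)OCCO1 | intermediate
17 | (2R,3S,5R,6S)-5-hydroxy-6-(2-hydroxypropan-2-yl)-3-methyl-2-(2-oxobutyl)cycloheptan-1-one | O=C1C[C@H](C(C)(C)O)[C@H](O)C[C@H](C)[C@H]1CC(=O)CC | intermediate (not isolated)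
18 | (5S,6R,8S,8aR)-6-hydroxy-5-(2-hydroxypropan-2-yl)-3,8-dimethyl-4,5,6,7,8,8a-hexahydroazulen-2(1H)-one | O[C@@H]1C[C@H](C)[C@H]2CC(=O)C(C)=C2C[C@@H]1C(C)(C)O | intermediate
19 | (5S,6R,8S,8aR)-5-(2-hydroxypropan-2-yl)-3,8-dimethyl-2-oxo-1,2,4,5,6,7,8,8a-octahydroazulen-6-yl propanoate | CCC(=O)O[C@@H]1C[C@H](C)[C@H]2CC(=O)C(C)=C2C[C@@H]1C(C)(C)O | intermediate
20 | (5S,6R,8S,8aR)-5-(2-acetoxypropan-2-yl)-3,8-dimethyl-2-oxo-1,2,4,5,6,7,8,8a-octahydroazulen-6-yl propanoate | CCC(=O)O[C@@H]1C[C@H](C)[C@H]2CC(=O)C(C)=C2C[C@@H]1C(C)(C)OC(C)=O | target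

Total step count: 11. Longest linear sequence: 11 steps (from 1).

**Steps most likely to fail**

Step 8. The uncyclised C6 radical may be captured by stannane or oxygen before the oxane ring has inverted to the diaxial conformer, or oxygen capture at C11 may be incomplete. The fallback separates bond formation from oxygenation and sets out from 14. Cobalt-mediated cyclisation (Co(dmgH)2(py)Cl, NaBH4, NaOH, EtOH, 50 °C) releases the C6 radical reversibly from an alkylcobalt with no hydrogen donor or oxygen present. After the same 5-exo closure, the tertiary alkylcobalt loses a cobalt hydride to give the isopropenyl bridged ketal F1. Mukaiyama hydration of F1 (Co(acac)2, PhSiH3, O2, THF) then adds water in the Markovnikov sense and returns to the route at 16.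

Step 7. Methanol may capture the oxocarbenium ion with poor facial selectivity, giving the ketal anomer whose CH2Br group is trans to the C8 alkenyl group and cannot bridge; the enol ether may also isomerise into the ring. The fallback makes C5 configurationally mobile and sets out from 13. NBS in wet THF (NaHCO3) gives the bromomethyl hemiketal F2, whose anomers interconvert through the open hydroxy ketone. Under the conditions of step 8 only the cis anomer can close, and the equilibrium feeds it, to give the bridged hemiketal F3. F3 is taken into the acid stage of step 9 and returns to the route at 17.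

Step 9. Under hydroxide C1 may epimerise, the aldol may close in the bridged direction, or dehydration of the tertiary aldol may stall. The fallback sets out from 16: the sequence is stopped after the acid stage and 17 is isolated. Its C8 hydroxyl is propionylated (propanoic anhydride, pyridine, DMAP) to the keto ester F4. The cyclopentenone is then closed by amine catalysis (pyrrolidine, AcOH, toluene, 60 °C; enamine aldol condensation), which returns to the route at 19.

**Further compounds**
F1 | step 8 | (1R,2R,3S,5R,6R)-2-[(2-ethyl-1,3-dioxolan-2-yl)methyl]-1-methoxy-3-methyl-6-(prop-1-en-2-yl)-8-oxabicyclo[3.2.1]octane | CO[C@]12C[C@H](C(C)=C)[C@H](O1)C[C@H](C)[C@H]2CC1(CC)OCCO1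
F2 | step 7 | (3R,4S,6R)-2-(bromomethyl)-3-[(2-ethyl-1,3-dioxolan-2-yl)methyl]-4-methyl-6-(2-methylprop-1-en-1-yl)oxan-2-ol (interconverting C2 anomers) | OC1(CBr)[C@H](CC2(CC)OCCO2)[C@@H](C)C[C@H](C=C(C)C)O1
F3 | step 7 | (1R,2R,3S,5R,6S)-2-[(2-ethyl-1,3-dioxolan-2-yl)methyl]-6-(2-hydroxypropan-2-yl)-3-methyl-8-oxabicyclo[3.2.1]octan-1-ol | O[C@]12C[C@H](C(C)(C)O)[C@H](O1)C[C@H](C)[C@H]2CC1(CC)OCCO1
F4 | step 9 | (1R,2S,5R,6S)-2-(2-hydroxypropan-2-yl)-6-methyl-4-oxo-5-(2-oxobutyl)cycloheptyl propanoate | CCC(=O)O[C@@H]1C[C@H](C)[C@@H](CC(=O)CC)C(=O)C[C@@H]1C(C)(C)O
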